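# Proposed total synthesis of brianthein V by allenyl anionic oxy-Cope ring expansion

## Structural features

Brianthein V (44) is a bicyclo[8.4.0]tetradecane. A cyclohexane (ring A: C1, C10, C11, C12, C13, C14) is trans-fused through C1–C10 to a ten-membered carbocycle (C1 to C10), which carries a γ-lactone (C7, C8, C17, C19, O) trans-fused at C7–C8. There are twelve stereocentres: C1 is quaternary and flanked by C2, C10 and C14, the run C6 to C14 (through C10) is stereogenic without a break, and C17 sits α to the lactone carbonyl. The C15 methyl, the C20 methyl and O9 lie on one face, so any six-membered ring through C1, C10 and C9 holds them syn-axial and strained. The fragile groups are the secondary allylic chloride at C6, the 2-substituted diene C3=C4–C5=C16, the β-hydroxy lactone (retro-aldol, dehydration, C17 epimerisation), the ring A epoxide and three esters of two kinds. The real difficulty is the ten-membered ring: it contains a Z alkene and an exocyclic methylene and is functionalised at six of its ten carbons, and it should be made without a macrocyclisation. The key step uses the 1,5-relation of the Z C3=C4 alkene, the C5=C16 methylene and carbonyl-level C8 across the C5–C6 bond. This is the pattern left by an oxy-Cope shift of a C8 vinyl carbinol and a C3 allenyl group across a C3–C8 bond, so the medium ring can come from a decalin (ring A plus ring B: C1, C2, C3, C8, C9, C10).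

## Logic of the disconnections

44 ⇒ 41 (via 43, 42). The O2–acyl and O12–acyl bonds and the two C–O bonds of the C13/C14 epoxide are cut. Esters cannot pass the basic steps and the epoxide cannot pass acid or chloride, so both are left to the end. The gain is that the free 12α-hydroxyl of 41 can deliver the epoxide oxygen to its own face. The demand is that O12 be the only free allylic hydroxyl at that point (O2 still silylated) and that the tertiary C8 hydroxyl is not acylated.

41 ⇒ 38 (via 40, 39). The O9–acetyl bond is cut and the free hydroxyls are replaced by three groups removable one at a time (fluoride for O2, DDQ for O9, cerium for O12). This is what allows one acetate and two butanoates to be placed. The demand is that two oxidative deprotections spare the diene and the allylic chloride.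

38 ⇒ 36 ⇒ 34 + 35 (via 37). The lactone C19–O7 bond and the C6–Cl bond are cut together, because both come from one trans epoxide opened at allylic C6 with inversion. The C8–C17 bond is then cut as an aldol. Four centres (C6, C7, C8, C17) are traced to one epoxy ketone and a three-carbon ester. The demand is chloride at C6 and not C16, carbonyl attack anti to the C7–O and C9–O bonds, and thermodynamic correction of C17 in the lactone if needed.

34 ⇒ 33 ⇒ 29. The epoxide C–O bonds are cut to give the E enone, and the C6=C7 unsaturation is removed. The demand is enolisation toward C7 only and a facial preference in the peroxide addition, which is the weakest point of the plan.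

29 ⇒ 27 (key step). The C5–C6 bond is cut and C3–C8 re-formed. The ten-membered ring becomes a trans-decalin, and the Z alkene and the methylene become an allene and a vinyl group. The demand on 27 is an axial C8 vinyl group, an equatorial C3 allenyl group, a free tertiary hydroxyl, base-stable ethers and no silyl group on O9.

27 ⇒ 24 ⇒ 21 ⇒ 18 + 19 + 22. The allene is traced to a propargylic C4–O bond, the C8–C7 bond to a carbonyl addition, and the C3–C4 bond to an aldol reaction. All three operations use the C8 ketone of 18 and the shielded β face of ring B. The demand is enolisation toward C3 and α-face attack at C3 and C8.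

18 ⇒ 16. The C2–C3 bond of ring B is cut (aldol). The bicycle becomes a monocycle whose C1 and C10 substituents are already trans. The demand is an equatorial oxygen at C2.

16 ⇒ 14 ⇒ 12 ⇒ 11 ⇒ 9 + 10. The C8 carbonyl is traced to an alkyne, the C9–H bond to a ketone reduction, and the C9–C8 bond to an acetylide acylation. This turns the dissonant C8/C9 dioxygenation into standard steps and places C9 under catalyst control.

9 ⇒ 8 ⇒ 7 ⇒ 6 ⇒ 5 ⇒ 4. These are functional group changes in ring A: the O12–aryl bond (formed with inversion), the amide, the C12–H bond, the acetal and the C13=C14 bond from the enol ether.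

4 ⇒ 2 + 3 and 2 ⇒ 1. The C1–C14 and C10–C11 bonds are cut (Diels–Alder). Ring A with C1, C10 and C11 comes from two small achiral partners. The demand is formyl-directed regiochemistry, formyl-exo topology and catalyst-controlled facial selectivity.

## Other disconnections considered

Alternative 1: The cut is through C1–C14 and C10–C11, taking ring A apart into 2 and 3. The forward step is the formyl-exo Diels–Alder reaction under a chiral oxazaborolidinium catalyst, giving A1.
- In its favour: one catalytic step makes ring A, the quaternary C1 and the C10 and C11 centres with C15, C9 and C20 all cis. The regiochemistry follows from polarity (C11 nucleophilic, C10 β to the bound formyl group).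
- Against it as the strategic step: it does not address the ten-membered ring, the chloride or the lactone, and the C10 and C11 centres of A1 are epimerisable and contra-thermodynamic.
- Comparison: it is a complement and not a rival. A1 is identical with 4 and the reaction is step 2 of the chosen route. In stereocentres set per step it is better than the ring expansion (three against none). In rings made it is equal (one each). It is bimolecular and catalyst-controlled, where the [3,3] shift is unimolecular and substrate-controlled. It does not shorten the route, because everything after ring A is still required.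

Alternative 2: The cut is through C1–C10 and C13–C14. On heating at high dilution the open-chain trienone A3 (silyloxydiene C10–C13, isopropenyl ketone C14=C1–C2, lactone and chloride in place) would close ring A and the ten-membered ring to A2.
- In its favour: two rings and the C1 and C10 centres are formed in one late step from a single chain, and diene and dienophile are polarity-matched (C13 to C14).
- Against it: the ten-membered ring is closed by forming the most hindered bond (quaternary C1 to tertiary C10) at a large entropic cost. A3 contains a cross-conjugated divinyl ketone, a second diene (C3=C4–C5=C16), an allylic chloride and a β-hydroxy lactone, all of which can react on heating. Trans fusion and facial selectivity rest on remote centres in a flexible chain. After A2, the C2 reduction, C11 protonation, C12 reduction, C13=C14 desaturation, epoxidation and acylations remain, all on a chlorinated lactone.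
- Comparison: in rings and centres formed by the key step it is better than the chosen plan. Both steps are thermally allowed pericyclic reactions, but the oxy-Cope shift runs inside a rigid frame and is driven by enolate formation and strain release, whereas the cycloaddition must pay for medium-ring closure. In longest linear sequence it could be equal or shorter through convergence, but the C6–C9/C17 array of A3 would have to be built without ring control.

Alternative 3: The cut is C8–C17. SmI2 (divalent samarium) would convert the C7 2-bromopropanoate A5 into a samarium enolate (trivalent samarium) that adds to the C8 ketone and closes the lactone to A4.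
- In its favour: delivery from O7 makes the regiochemistry certain. The conditions are neutral and cold, which suits a β-chloro ketone better than a lithium enolate does; on this point it is better than step 19. C8 and C17 are set in one compact chelated transition state.
- Against it: it is an end-game step and does not address how the ten-membered ketone is reached. A5 carries an α-acyloxy ketone (reductive C7–O cleavage competes), an allylic chloride and an epoxide. The trans fusion depends on ring conformation.
- Comparison: it is compatible with the ring expansion and is held as the fallback for step 19. Its step count (chloride opening, acylation, cyclisation) is about equal to the aldol and opening–lactonisation pair used here.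

Key step: step 16

Remarks on the chemistry:
- Briarane numbering is used throughout; in the decalins β is the face of the C15 methyl group, and the SMILES in the compound list define absolute configuration.
- The sense of induction in step 2 is taken from the usual model for formyl-bound 2-substituted enals with this catalyst class; the (R)-diphenylprolinol-derived catalyst is written and its mirror image would be used if the model pointed to the other face.
- In 21 and 23 to 26 the C4 centre is left undefined because both epimers converge on the allene.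
- Three identical acetal ethers on O2, O9 and O12 could not lead to one acetate and two butanoates and would need acid at the end, so 27 carries a silyl ether (O2), a 4-methoxybenzyl ether (O9, next to the alkoxide, where a silyl group could migrate) and a 4-methoxyphenyl ether (O12).
- The C8 vinyl group is added directly, so no aluminium hydride meets the allene.

## Route

Step 1
Reactants: 1 pent-1-en-3-one
Product: 2 (Z)-3-(triethylsilyloxy)penta-1,3-diene
Conditions: Et3SiOTf, Et3N, Et2O, 0 °C
Reagents that add atoms: triethylsilyl trifluoromethanesulfonate, CC[Si](CC)(CC)OS(=O)(=O)C(F)(F)F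
Why: Soft enolisation and O-silylation of an ethyl ketone; the Z enol ether is the usual product and places the methyl group on the outside of the s-cis diene.

Step 2
Reactants: 2 (Z)-3-(triethylsilyloxy)penta-1,3-diene; 3 ethyl (E)-3-methyl-4-oxobut-2-enoate
Product: 4 ring A cycloadduct (C2 aldehyde, C9 ethyl ester, C12/C13 silyl enol ether)
Conditions: (R)-o-tolyl-oxazaborolidinium triflimide [from (R)-diphenylprolinol, o-tolylboroxine, HNTf2] (cat.), CH2Cl2, −78 °C
Reagents that add atoms: none
Why: Catalytic asymmetric Diels–Alder reaction: boron binds the formyl oxygen, so C10 (β to it) joins the nucleophilic C11 of the silyloxydiene and C1 joins C14. The E dienophile sets C2 and C9 trans, the 2-substituted enal reacts formyl-exo (ester endo), which puts C20 cis to C9 and C15, and the catalyst chooses the enal face (1S,10S,11R).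

Step 3
Reactants: 4 ring A cycloadduct
Product: 5 ring A enone (C12 ketone, C13=C14)
Conditions: Pd(OAc)2 (1.1 equiv), MeCN, rt
Reagents that add atoms: none
Why: Saegusa oxidation: the silyl enol ether gives a palladium enolate (divalent palladium) whose β-hydride elimination can only go toward C14; the neutral conditions leave the epimerisable C10 and C11 centres alone.

Step 4
Reactants: 5 ring A enone
Product: 6 C2 dimethyl acetal of 5
Conditions: HC(OMe)3, CeCl3·7H2O (cat.), MeOH, rt
Reagents that add atoms: trimethyl orthoformate, COC(OC)OC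
Why: Lanthanide-catalysed acetal formation is selective for the aldehyde over the conjugated ketone; C2 stays masked until ring B is closed.

Step 5
Reactants: 6 C2 dimethyl acetal
Product: 7 12β-allylic alcohol
Conditions: 9-BBN, THF, 0 °C → rt; then HOCH2CH2NH2
Reagents that add atoms: none
Why: 1,2-Reduction of the enone by a bulky dialkylborane that leaves the ester alone; hydride should enter from the α face, away from the axial C9 ester (or, in the minor ring conformer, the axial C20 methyl), giving the 12β alcohol needed for an invertive etherification.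

Step 6
Reactants: 7 12β-allylic alcohol
Product: 8 N-methoxy-N-methylamide with free 12β-hydroxyl
Conditions: MeNH(OMe)·HCl, i-PrMgCl, THF, −20 → 0 °C
Reagents that add atoms: N,O-dimethylhydroxylamine hydrochloride, Cl.CNOC
Why: Aminolysis of the ester by the magnesium amide gives the acyl donor for a single later addition; any bridged γ-lactone formed between the cis 1,3-related C12 hydroxyl and the C9 ester is opened by the same reagent, and the low temperature protects C10.

Step 7
Reactants: 8 hydroxy N-methoxy-N-methylamide
Product: 9 12α-(4-methoxyphenyl) ether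
Conditions: 4-MeOC6H4OH, PPh3, DIAD, toluene, 0 °C → rt
Reagents that add atoms: 4-methoxyphenol, COc1ccc(O)cc1
Why: Mitsunobu etherification: SN2 displacement of the activated allylic oxygen inverts C12 to the α configuration of the target and installs a base-stable, oxidatively removable group in the same step; SN2′ attack at neopentyl C14 is disfavoured, and the cis amide cannot participate from the rear.

Step 8
Reactants: 9 12α-aryl ether amide; 10 ethynyltrimethylsilane
Product: 11 C9 ynone
Conditions: 10, n-BuLi, THF, −78 °C; then 9, −78 → 0 °C; NH4Cl (aq)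
Reagents that add atoms: none
Why: Acylation of the lithium acetylide by the N-methoxy-N-methylamide; the chelated tetrahedral intermediate prevents a second addition and releases the ketone only on work-up. The two alkyne carbons become C8 and C3.

Step 9
Reactants: 11 C9 ynone
Product: 12 (9S)-propargylic alcohol
Conditions: RuCl[(S,S)-TsDPEN](p-cymene) (cat.), i-PrOH, rt
Reagents that add atoms: none
Why: Asymmetric transfer hydrogenation of an alkynyl ketone: the alkynyl group takes the place of the aryl group in the catalyst's transition state, so the (S,S) catalyst should give the 9S carbinol under reagent control, in the same sense as Felkin–Anh attack anti to the quaternary C1.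

Step 10
Reactants: 12 (9S)-propargylic alcohol
Product: 14 terminal alkyne 9-O-(4-methoxybenzyl) ether, via silylalkyne ether 13 (not isolated)
Conditions: NaH, 4-MeOC6H4CH2Cl, n-Bu4NI, DMF, 0 °C → rt; then MeOH, K2CO3, rt
Reagents that add atoms: 4-methoxybenzyl chloride, COc1ccc(CCl)cc1
Why: Williamson etherification of the propargylic alkoxide, then methanolysis of the alkynyl C–Si bond in the same flask; O9 receives a non-silyl group because it will sit next to the C8 alkoxide in the key step.

Step 11
Reactants: 14 terminal alkyne
Product: 16 keto aldehyde, via methyl ketone acetal 15 (not isolated)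
Conditions: Ph3PAuNTf2 (cat.), H2O, 1,4-dioxane, 50 °C; then 1 M HCl, THF, rt
Reagents that add atoms: water, O
Why: Markovnikov hydration of the terminal alkyne (π-acid catalysis by monovalent gold) places the carbonyl on C8 and makes C3 a methyl group; aqueous acid then frees the C2 aldehyde, which has no α-hydrogen. Water is used in excess so that hydration outruns side reactions of the benzylic ether.

Step 12
Reactants: 16 keto aldehyde
Product: 18 trans-decalin C8 ketone with 2β-silyloxy group, via enol silane 17 (not isolated)
Conditions: t-BuMe2SiOTf (1.3 equiv), i-Pr2NEt, CH2Cl2, −78 → −30 °C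
Reagents that add atoms: tert-butyldimethylsilyl trifluoromethanesulfonate, CC(C)(C)[Si](C)(C)OS(=O)(=O)C(F)(F)F
Why: One-pot enol silane formation and intramolecular Mukaiyama aldol reaction: soft enolisation occurs at the methyl group (C3), away from the alkoxy-bearing C9, and the enol silane adds to the silyl-activated aldehyde through a chair-like open transition state with the bulky silyloxonium oxygen equatorial. This sets 2β-O and leaves it silylated; the C1–C2 and C10–C9 bonds are trans on ring A, so the decalin is trans-fused.

Step 13
Reactants: 18 trans-decalin C8 ketone; 19 3-(trimethylsilyl)prop-2-ynal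
Product: 21 C3 aldol adduct, via lithium enolate 20 (not isolated)
Conditions: LiN(i-Pr)2, THF, −78 °C; then 19; AcOH, −78 °C
Reagents that add atoms: none
Why: Kinetic deprotonation removes the axial C3 hydrogen (C9 has only an equatorial hydrogen, poorly aligned with the carbonyl, and the equatorial O2 is not aligned for β-elimination). The aldehyde adds on the α face of C3 because the β face is closed by the syn-axial C15 methyl and O9, giving the 3α (equatorial) side chain; the C4 configuration does not matter.

Step 14
Reactants: 21 C3 aldol adduct; 22 vinylmagnesium bromide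
Product: 24 C8 vinyl carbinol with free terminal alkyne, via silylalkyne diol 23 (not isolated)
Conditions: CH2=CHMgBr (excess), CeCl3, THF, −78 °C; then MeOH, K2CO3, rt
Reagents that add atoms: none
Why: Organocerium 1,2-addition (which suppresses enolisation and retro-aldol cleavage) from the α face: attack is anti to the axial C9–O bond (Felkin–Anh) and avoids the axial ether on the β face, so the vinyl group is axial and the C8 hydroxyl is β and equatorial. Methanolic carbonate then removes the alkynyl silyl group.

Step 15
Reactants: 24 C8 vinyl carbinol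
Product: 27 oxy-Cope precursor (3α-allenyl, 8α-vinyl, 8β-hydroxyl), via sulfonylhydrazine 25 (not isolated), via propargylic diazene 26 (not isolated)
Conditions: 2-O2NC6H4SO2NHNH2, PPh3, DEAD, THF, −15 °C → rt
Reagents that add atoms: none
Why: Myers allene synthesis: Mitsunobu displacement of the secondary propargylic hydroxyl by the arenesulfonylhydrazine (the tertiary C8 hydroxyl is inert), loss of sulfinic acid, and retro-ene loss of N2 from the diazene, which delivers hydrogen to C16 and forms the C4=C5=C16 allene. No stereocentre is made, so the C4 epimers converge.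

Step 16
Reactants: 27 oxy-Cope precursor
Product: 29 ten-membered C8 ketone with Z C3=C4 and C5=C16 methylene, via potassium enolate 28 (not isolated)
Conditions: KH, 18-crown-6, THF, 0 °C → rt; then NH4Cl (aq), −78 °C
Reagents that add atoms: none
Why: Deprotonation of the C8 hydroxyl gives a crown-separated potassium alkoxide whose oxygen weakens the C3–C8 bond and triggers a [3,3]-sigmatropic shift through the chair array C5–C4–C3–C8–C7–C6: the central allene carbon C5 bonds to the vinyl terminus C6, C3–C8 breaks, and enolate 28 forms with its double bond fixed between C7 and C8; cold protonation gives 29. The closest known reaction type is the anionic oxy-Cope ring expansion of 1,2-dialkenylcyclohexanols to cyclodec-5-enones, here with an allene as one partner as in known allenyl oxy-Cope shifts. No ring is closed by bond formation: the ten-membered ring arises by a four-carbon enlargement of ring B, with C5–C6 formed across the chair while the ring bond C3–C8 is lost. No stereocentre is created, and C1, C2, C9, C10, C11 and C12 are untouched. The step needs Z geometry at C3=C4 and a single enolate regioisomer; on the trans-decalin the axial C8 vinyl and equatorial C3 allenyl groups are gauche and can reach each other only in the chair that has C2 pseudoaxial on C3 (Z alkene) and C9 pseudoequatorial on C8. The allene π bond that takes no part remains as the C5=C16 methylene, conjugated with C3=C4. Release of the syn-axial strain among C15, C20 and O9 and formation of a delocalised enolate make the shift irreversible, and the equatorial O2 silyl group cannot reach the alkoxide.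

Step 17
Reactants: 29 ten-membered C8 ketone
Product: 33 (6E)-enone, via lithium enolate 30 (not isolated), via selenide 31 (not isolated), via selenoxide 32 (not isolated)
Conditions: LiN(SiMe3)2, THF, −78 °C; PhSeBr; then H2O2, pyridine, CH2Cl2, 0 °C → rt
Reagents that add atoms: none
Why: Kinetic enolisation at the C7 methylene (C9 is a hindered alkoxy methine), selenenylation, and selenoxide syn-elimination toward C6, which carries the only β-hydrogens; as in amine oxide eliminations of ten-membered rings, the syn transition state with C5 and C8 anti should give the E enone.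

Step 18
Reactants: 33 (6E)-enone
Product: 34 (6R,7S)-6,7-trans-epoxy ketone
Conditions: t-BuOOH, n-BuLi, THF, −78 → −20 °C
Reagents that add atoms: tert-butyl hydroperoxide, CC(C)(C)OO
Why: Weitz–Scheffer epoxidation with lithium tert-butyl peroxide under aprotic conditions that do not epimerise C9: conjugate addition at C6 and closure of the enolate give the trans α,β-epoxy ketone and leave the C5=C16 bond alone. The peroxide is expected to add to the outer face of the enone in the conformer with the C8 carbonyl anti to the C9–O dipole, giving the 6R,7S epoxide; this facial choice is the least secure stereochemical point of the route.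

Step 19
Reactants: 34 epoxy ketone; 35 ethyl propanoate
Product: 36 C8 aldol adduct (8R, 17R) with the epoxide intact
Conditions: LiN(i-Pr)2, 35, THF, −78 °C; then 34; AcOH, −78 °C
Reagents that add atoms: none
Why: Aldol addition of the ester enolate to the ketone: attack anti to the epoxide C7–O bond (the usual sense for α,β-epoxy ketones) and anti to the C9–O bond (Felkin–Anh, non-chelating lithium in THF) both lead to the 8R carbinol. C17 is set kinetically; if its epimer forms, it should converge at lactone 38 on DBU equilibration, because there the C18 methyl trans to C9 is the more stable arrangement.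

Step 20
Reactants: 36 C8 aldol adduct
Product: 38 chloro hydroxy γ-lactone, via chlorohydrin ester 37 (not isolated)
Conditions: ClTi(O-i-Pr)3, CH2Cl2, 0 °C → rt
Reagents that add atoms: chlorotitanium triisopropoxide, CC(C)O[Ti](Cl)(OC(C)C)OC(C)C
Why: Titanium-mediated opening of a 2,3-epoxy alcohol at the carbon remote from the carbinol: chloride attacks the allylic C6 with inversion (attack at C7 is blocked by the quaternary C8), giving the anti 6-chloro-7-alkoxide. The titanium alkoxide at O7 then closes the γ-lactone on the ester by transesterification (5-exo-trig).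

Step 21
Reactants: 38 chloro hydroxy γ-lactone
Product: 39 C9 alcohol
Conditions: DDQ, CH2Cl2/pH 7 buffer, 0 °C
Reagents that add atoms: none
Why: Oxidative cleavage of the 4-methoxybenzyl ether (benzylic hydride abstraction, then hydrolysis of the oxocarbenium ion); the aryl ether on O12, the silyl ether and the chloride are unaffected, and water suppresses acetal formation with the C8 hydroxyl.

Step 22
Reactants: 39 C9 alcohol
Product: 40 C9 acetate
Conditions: Ac2O, DMAP, pyridine, CH2Cl2, 0 °C → rt
Reagents that add atoms: acetic anhydride, CC(=O)OC(C)=O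
Why: Acylation of the secondary C9 hydroxyl; the tertiary C8 hydroxyl stays free under these mild conditions.

Step 23
Reactants: 40 C9 acetate
Product: 41 12α-allylic alcohol
Conditions: (NH4)2Ce(NO3)6, pyridine, MeCN/H2O, 0 °C
Reagents that add atoms: none
Why: Oxidative dearylation of the 4-methoxyphenyl ether: tetravalent cerium oxidises the arene to benzoquinone and releases the C12 hydroxyl with retention, since the C12–O bond is not broken.

Step 24
Reactants: 41 12α-allylic alcohol
Product: 42 13α,14α-epoxy 12α-alcohol
Conditions: VO(acac)2 (cat.), t-BuOOH, CH2Cl2, 0 °C → rt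
Reagents that add atoms: tert-butyl hydroperoxide, CC(C)(C)OO
Why: Hydroxyl-directed epoxidation: the vanadate ester of the pseudoaxial 12α-hydroxyl delivers oxygen to the α face of C13=C14, which is also the face anti to C15, giving the cis epoxy alcohol. The diene has no free allylic hydroxyl (O2 is silylated), and the tertiary C8 hydroxyl is too remote and hindered to compete.

Step 25
Reactants: 42 epoxy alcohol
Product: 43 2,12-diol
Conditions: HF·pyridine, pyridine, THF, 0 °C → rt
Reagents that add atoms: none
Why: Buffered fluoride cleavage of the secondary silyl ether, under conditions that spare the epoxide, the esters and the chloride.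

Step 26
Reactants: 43 2,12-diol
Product: 44 brianthein V
Conditions: (n-PrCO)2O, Et3N, DMAP, CH2Cl2, 0 °C → rt
Reagents that add atoms: butanoic anhydride, CCCC(=O)OC(=O)CCC
Why: Double acylation of the secondary O2 and O12 hydroxyls; the tertiary C8 hydroxyl remains free, as in the target.

## Compound list

1 | pent-1-en-3-one | C=CC(=O)CC | starting material
2 | (Z)-3-(triethylsilyloxy)penta-1,3-diene | C=C/C(O[Si](CC)(CC)CC)=C/C | intermediate
3 | ethyl (E)-3-methyl-4-oxobut-2-enoate | O=C/C(C)=C/C(=O)OCC | starting material
4 | ring A cycloadduct, ethyl (1S,2R,6S)-6-formyl-2,6-dimethyl-3-(triethylsilyloxy)cyclohex-3-ene-1-carboxylate (briarane C10, C11, C1; C15, C9 and C20 cis) | O=C[C@]1(C)[C@H]([C@@H](C)C(O[Si](CC)(CC)CC)=CC1)C(=O)OCC | intermediate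
5 | ring A enone, ethyl (1S,2R,6S)-6-formyl-2,6-dimethyl-3-oxocyclohex-4-ene-1-carboxylate | O=C[C@]1(C)[C@H]([C@@H](C)C(=O)C=C1)C(=O)OCC | intermediate
6 | C2 dimethyl acetal of 5, ethyl 6-(dimethoxymethyl)-2,6-dimethyl-3-oxocyclohex-4-ene-1-carboxylate, stereocentres as in 5 | COC(OC)[C@]1(C)[C@H]([C@@H](C)C(=O)C=C1)C(=O)OCC | intermediate
7 | 12β-allylic alcohol (hydroxyl cis to the C20 methyl and the ester), ethyl 6-(dimethoxymethyl)-3-hydroxy-2,6-dimethylcyclohex-4-ene-1-carboxylate | COC(OC)[C@]1(C)[C@H]([C@@H](C)[C@@H](O)C=C1)C(=O)OCC | intermediate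
8 | N-methoxy-N-methylamide of 7, 12β-hydroxyl free | COC(OC)[C@]1(C)[C@H]([C@@H](C)[C@@H](O)C=C1)C(=O)N(C)OC | intermediate
9 | 12α-(4-methoxyphenyl) ether of the amide (C12 inverted, oxygen trans to the C20 methyl) | COC(OC)[C@]1(C)[C@H]([C@@H](C)[C@H](Oc3ccc(OC)cc3)C=C1)C(=O)N(C)OC | intermediate
10 | ethynyltrimethylsilane | C#C[Si](C)(C)C | starting material
11 | C9 ynone (C9 carbonyl bearing the trimethylsilylethynyl group C8≡C3), C2 acetal, 12α-aryloxy | COC(OC)[C@]1(C)[C@H]([C@@H](C)[C@H](Oc3ccc(OC)cc3)C=C1)C(=O)C#C[Si](C)(C)C | intermediate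
12 | (9S)-propargylic alcohol | COC(OC)[C@]1(C)[C@H]([C@@H](C)[C@H](Oc3ccc(OC)cc3)C=C1)[C@H](O)C#C[Si](C)(C)C | intermediate
13 | 9-O-(4-methoxybenzyl) ether of 12, silylalkyne | COC(OC)[C@]1(C)[C@H]([C@@H](C)[C@H](Oc3ccc(OC)cc3)C=C1)[C@H](OCc5ccc(OC)cc5)C#C[Si](C)(C)C | intermediate
14 | terminal alkyne (C8≡C3H), 9-O-(4-methoxybenzyl), C2 acetal, 12α-aryloxy | COC(OC)[C@]1(C)[C@H]([C@@H](C)[C@H](Oc3ccc(OC)cc3)C=C1)[C@H](OCc5ccc(OC)cc5)C#C | intermediate
15 | C8 methyl ketone with C2 dimethyl acetal | COC(OC)[C@]1(C)[C@H]([C@@H](C)[C@H](Oc3ccc(OC)cc3)C=C1)[C@H](OCc5ccc(OC)cc5)C(C)=O | intermediate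
16 | keto aldehyde: C2 aldehyde, C8 methyl ketone (C3 methyl), (9S)-O-(4-methoxybenzyl), 12α-O-(4-methoxyphenyl) | O=C[C@]1(C)[C@H]([C@@H](C)[C@H](Oc3ccc(OC)cc3)C=C1)[C@H](OCc5ccc(OC)cc5)C(C)=O | intermediate
17 | C8 tert-butyldimethylsilyl enol ether (C8=C3) of 16 | O=C[C@]1(C)[C@H]([C@@H](C)[C@H](Oc3ccc(OC)cc3)C=C1)[C@H](OCc5ccc(OC)cc5)C(=C)O[Si](C)(C)C(C)(C)C | intermediate
18 | trans-decalin C8 ketone (rings A and B): 2β-silyloxy (equatorial), 9β-(4-methoxybenzyloxy) (axial), 12α-(4-methoxyphenoxy), C13=C14, 1β-methyl, 11β-methyl, 10α-H | C1[C@H](O[Si](C)(C)C(C)(C)C)[C@]2(C)[C@H]([C@@H](C)[C@H](Oc3ccc(OC)cc3)C=C2)[C@H](OCc5ccc(OC)cc5)C1=O | intermediate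
19 | 3-(trimethylsilyl)prop-2-ynal | O=CC#C[Si](C)(C)C | starting material
20 | lithium C3=C8 enolate of 18 | [Li+].[O-]C1=C[C@H](O[Si](C)(C)C(C)(C)C)[C@]2(C)[C@H]([C@@H](C)[C@H](Oc3ccc(OC)cc3)C=C2)[C@@H]1OCc5ccc(OC)cc5 | intermediate
21 | aldol adduct: 18 with a 3α (equatorial) 1-hydroxy-3-(trimethylsilyl)prop-2-ynyl group (C4 epimers) | C[Si](C)(C)C#CC(O)[C@H]1[C@H](O[Si](C)(C)C(C)(C)C)[C@]2(C)[C@H]([C@@H](C)[C@H](Oc3ccc(OC)cc3)C=C2)[C@H](OCc5ccc(OC)cc5)C1=O | intermediate
22 | vinylmagnesium bromide | C=C[Mg]Br | starting material
23 | C8 carbinol (8β-hydroxyl equatorial, 8α-vinyl axial), silylalkyne still in place (C4 epimers) | C[Si](C)(C)C#CC(O)[C@H]1[C@H](O[Si](C)(C)C(C)(C)C)[C@]2(C)[C@H]([C@@H](C)[C@H](Oc3ccc(OC)cc3)C=C2)[C@H](OCc5ccc(OC)cc5)[C@@]1(O)C=C | intermediate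
24 | diol with free alkyne: 3α-(1-hydroxyprop-2-ynyl), 8β-hydroxyl, 8α-vinyl (C4 epimers) | C#CC(O)[C@H]1[C@H](O[Si](C)(C)C(C)(C)C)[C@]2(C)[C@H]([C@@H](C)[C@H](Oc3ccc(OC)cc3)C=C2)[C@H](OCc5ccc(OC)cc5)[C@@]1(O)C=C | intermediate
25 | C4 N-amino-N-(2-nitrobenzenesulfonyl)amine (Mitsunobu product of 24) | C#CC(N(N)S(=O)(=O)c4ccccc4[N+](=O)[O-])[C@H]1[C@H](O[Si](C)(C)C(C)(C)C)[C@]2(C)[C@H]([C@@H](C)[C@H](Oc3ccc(OC)cc3)C=C2)[C@H](OCc5ccc(OC)cc5)[C@@]1(O)C=C | intermediate
26 | C4 propargylic diazene | C#CC(N=N)[C@H]1[C@H](O[Si](C)(C)C(C)(C)C)[C@]2(C)[C@H]([C@@H](C)[C@H](Oc3ccc(OC)cc3)C=C2)[C@H](OCc5ccc(OC)cc5)[C@@]1(O)C=C | intermediate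
27 | oxy-Cope precursor: trans-decalin with 3α (equatorial) propa-1,2-dienyl, 8α (axial) vinyl, 8β-hydroxyl, 2β-silyloxy, 9β-(4-methoxybenzyloxy), 12α-(4-methoxyphenoxy) | C=C=C[C@H]1[C@H](O[Si](C)(C)C(C)(C)C)[C@]2(C)[C@H]([C@@H](C)[C@H](Oc3ccc(OC)cc3)C=C2)[C@H](OCc5ccc(OC)cc5)[C@@]1(O)C=C | intermediate
28 | potassium C7=C8 enolate of 29 (C9 and C6 trans) | [K+].C=C1/C=C\[C@H](O[Si](C)(C)C(C)(C)C)[C@]2(C)[C@H]([C@@H](C)[C@H](Oc3ccc(OC)cc3)C=C2)[C@H](OCc5ccc(OC)cc5)/C([O-])=C/C1 | intermediate
29 | ten-membered C8 ketone: (3Z)-alkene, C5=C16 methylene, C13=C14, 2-silyloxy, 9-(4-methoxybenzyloxy), 12-(4-methoxyphenoxy); C1, C2, C9, C10, C11, C12 as in 27 | C=C1/C=C\[C@H](O[Si](C)(C)C(C)(C)C)[C@]2(C)[C@H]([C@@H](C)[C@H](Oc3ccc(OC)cc3)C=C2)[C@H](OCc5ccc(OC)cc5)C(=O)CC1 | intermediate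
30 | lithium C7=C8 enolate of 29 (geometry not defined) | [Li+].C=C1/C=C\[C@H](O[Si](C)(C)C(C)(C)C)[C@]2(C)[C@H]([C@@H](C)[C@H](Oc3ccc(OC)cc3)C=C2)[C@H](OCc5ccc(OC)cc5)C([O-])=CC1 | intermediate
31 | 7-(phenylselanyl) ketone (C7 epimers) | C=C1/C=C\[C@H](O[Si](C)(C)C(C)(C)C)[C@]2(C)[C@H]([C@@H](C)[C@H](Oc3ccc(OC)cc3)C=C2)[C@H](OCc5ccc(OC)cc5)C(=O)C([Se]c4ccccc4)C1 | intermediate
32 | 7-(phenylseleninyl) ketone | C=C1/C=C\[C@H](O[Si](C)(C)C(C)(C)C)[C@]2(C)[C@H]([C@@H](C)[C@H](Oc3ccc(OC)cc3)C=C2)[C@H](OCc5ccc(OC)cc5)C(=O)C([Se](=O)c4ccccc4)C1 | intermediate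
33 | (6E)-enone (C6=C7 conjugated with the C8 ketone) | C=C1/C=C\[C@H](O[Si](C)(C)C(C)(C)C)[C@]2(C)[C@H]([C@@H](C)[C@H](Oc3ccc(OC)cc3)C=C2)[C@H](OCc5ccc(OC)cc5)C(=O)/C=C/1 | intermediate
34 | (6R,7S)-6,7-trans-epoxy C8 ketone | C=C1/C=C\[C@H](O[Si](C)(C)C(C)(C)C)[C@]2(C)[C@H]([C@@H](C)[C@H](Oc3ccc(OC)cc3)C=C2)[C@H](OCc5ccc(OC)cc5)C(=O)[C@H]4O[C@@H]41 | intermediate
35 | ethyl propanoate | CCC(=O)OCC | starting material
36 | aldol adduct: (8R)-hydroxyl, C8 bearing (17R)-CH(CH3)CO2Et, (6R,7S)-epoxide intact | C=C1/C=C\[C@H](O[Si](C)(C)C(C)(C)C)[C@]2(C)[C@H]([C@@H](C)[C@H](Oc3ccc(OC)cc3)C=C2)[C@H](OCc5ccc(OC)cc5)[C@](O)([C@@H](C)C(=O)OCC)[C@H]4O[C@@H]41 | intermediate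
37 | chlorohydrin ester: (6S)-chloro, (7R)-hydroxyl, rest as 36 | C=C1/C=C\[C@H](O[Si](C)(C)C(C)(C)C)[C@]2(C)[C@H]([C@@H](C)[C@H](Oc3ccc(OC)cc3)C=C2)[C@H](OCc5ccc(OC)cc5)[C@](O)([C@@H](C)C(=O)OCC)[C@@H](O)[C@H]1Cl | intermediate
38 | chloro hydroxy γ-lactone (O7–C19 closed): 2-silyloxy, 9-(4-methoxybenzyloxy), 12-(4-methoxyphenoxy); C6, C7, C8, C17 as in 44 | C=C1/C=C\[C@H](O[Si](C)(C)C(C)(C)C)[C@]2(C)[C@H]([C@@H](C)[C@H](Oc3ccc(OC)cc3)C=C2)[C@H](OCc5ccc(OC)cc5)[C@]2(O)[C@@H](C)C(=O)O[C@H]2[C@H]1Cl | intermediate
39 | C9 alcohol of 38 | C=C1/C=C\[C@H](O[Si](C)(C)C(C)(C)C)[C@]2(C)[C@H]([C@@H](C)[C@H](Oc3ccc(OC)cc3)C=C2)[C@H](O)[C@]2(O)[C@@H](C)C(=O)O[C@H]2[C@H]1Cl | intermediate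
40 | C9 acetate | C=C1/C=C\[C@H](O[Si](C)(C)C(C)(C)C)[C@]2(C)[C@H]([C@@H](C)[C@H](Oc3ccc(OC)cc3)C=C2)[C@H](OC(C)=O)[C@]2(O)[C@@H](C)C(=O)O[C@H]2[C@H]1Cl | intermediate
41 | 12α-allylic alcohol (C9 acetate, 2-silyloxy) | C=C1/C=C\[C@H](O[Si](C)(C)C(C)(C)C)[C@]2(C)[C@H]([C@@H](C)[C@H](O)C=C2)[C@H](OC(C)=O)[C@]2(O)[C@@H](C)C(=O)O[C@H]2[C@H]1Cl | intermediate
42 | 13α,14α-epoxy 12α-alcohol | C=C1/C=C\[C@H](O[Si](C)(C)C(C)(C)C)[C@]2(C)[C@H]([C@@H](C)[C@H](O)[C@@H]3O[C@@H]32)[C@H](OC(C)=O)[C@]2(O)[C@@H](C)C(=O)O[C@H]2[C@H]1Cl | intermediate
43 | 2,12-diol (C8 hydroxyl also free), C9 acetate, epoxide, lactone and chloride as in 44 | C=C1/C=C\[C@H](O)[C@]2(C)[C@H]([C@@H](C)[C@H](O)[C@@H]3O[C@@H]32)[C@H](OC(C)=O)[C@]2(O)[C@@H](C)C(=O)O[C@H]2[C@H]1Cl | intermediate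
44 | brianthein V | C=C1/C=C\[C@H](OC(=O)CCC)[C@]2(C)[C@H]([C@@H](C)[C@H](OC(=O)CCC)[C@@H]3O[C@@H]32)[C@H](OC(C)=O)[C@]2(O)[C@@H](C)C(=O)O[C@H]2[C@H]1Cl | target

## Step count and least certain steps

Total: 26 steps. Longest linear sequence: 26 steps, from 1; compounds 3, 10, 19, 22 and 35 enter as purchased materials.

Step 16 (key step). What may go wrong: heterolytic cleavage of the C3–C8 bond of the alkoxide without C5–C6 bond formation (retro-addition, followed by loss of O2 from the C3 carbanion), or addition of the alkoxide to the allene. Both gain ground if the syn-axial strain among C15, C20 and O9 pushes ring B out of the chair, so that the vinyl and allenyl termini are no longer within bonding distance; the same distortion could erode the Z selectivity. Fallback: from 27, silylation of the tertiary hydroxyl (Me3SiOTf, 2,6-lutidine) gives the trimethylsilyl ether F1. Thermolysis (o-dichlorobenzene, 180 °C, sealed tube) brings about the neutral siloxy-Cope shift with the same bond changes and gives the ten-membered silyl enol ether F2. Mild methanolysis (K2CO3, MeOH, 0 °C) returns to 29.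

Step 12. What may go wrong: poor facial selectivity at the C2 aldehyde, because the preference for an equatorial silyloxonium oxygen is opposed by two gauche contacts with the C1 substituents. Closure of a ring that must hold C15, C20 and O9 syn-axial may also be slow, which gives time for enol silane formation toward C9 and loss of its configuration. Fallback: from 16, cyclisation under reversible aldol conditions (catalytic KO-t-Bu, t-BuOH/THF, −40 °C) gives the separable ketols, the 2β-hydroxy ketone F3 and the 2α-hydroxy ketone F4. F4 is returned to the equilibrium through retro-aldol cleavage, and F3 is silylated (t-BuMe2SiOTf, 2,6-lutidine) to 18.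

Step 15. What may go wrong: slow Mitsunobu activation of the hindered C4 carbinol, which leaves time for elimination to the enyne or for cyclodehydration onto the C8 hydroxyl. Fallback: from 24, selective acylation of the secondary propargylic hydroxyl (ClCO2Me, pyridine, CH2Cl2, 0 °C) gives the propargylic methyl carbonate F5. Pd2(dba)3 (zerovalent palladium), n-Bu3P and HCO2NH4 in THF then reduce it by hydride transfer to the allenylpalladium intermediate, the known formate reduction of propargylic carbonates to allenes, and give 27.

Step 18. What may go wrong: poor or reversed facial selectivity in the peroxide addition, because the two faces of the E enone are told apart only by the conformation of the medium ring. The wrong trans epoxide would carry the error into C6 and C7. Fallback: from 33, 1,2-reduction (NaBH4, CeCl3·7H2O, MeOH, −78 °C) gives the allylic alcohol F6. Titanium–tartrate (Sharpless) epoxidation (Ti(O-i-Pr)4, D-(−)-diisopropyl tartrate, t-BuOOH, 4 Å sieves, CH2Cl2, −20 °C) lets the tartrate, not the ring, choose the alkene face and gives the epoxy alcohol F7. By analogy with simple E allylic alcohols this tartrate should give the 6R,7R epoxide; the mismatched C8 epimer reacts slowly and is reoxidised to 33 with MnO2 and recycled. Dess–Martin oxidation of F7 returns to 34.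

Step 19 (and with it step 20). What may go wrong: attack on the wrong face of the C8 carbonyl if the medium ring overrides the Felkin–Anh preference, retro-aldol loss of the tertiary aldolate, and in the next step participation of the C19 ester at C7 or allylic transposition of chloride to C16. Fallback: from 34, the epoxide is opened first (ClTi(O-i-Pr)3 or anhydrous HCl, CH2Cl2, −40 °C) to the chlorohydrin ketone F8. Acylation of O7 (2-bromopropanoyl bromide, pyridine, CH2Cl2, −20 °C) gives the 2-bromopropanoate F9. SmI2 (divalent samarium) in THF at −78 °C then generates the samarium enolate (trivalent samarium), which adds to C8 from the tether and closes the lactone, so the sequence rejoins the route at 38.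

## Further compounds

F1 | step 16 | trimethylsilyl ether of 27 at O8 | C=C=C[C@H]1[C@H](O[Si](C)(C)C(C)(C)C)[C@]2(C)[C@H]([C@@H](C)[C@H](Oc3ccc(OC)cc3)C=C2)[C@H](OCc5ccc(OC)cc5)[C@@]1(O[Si](C)(C)C)C=C
F2 | step 16 | ten-membered C7=C8 trimethylsilyl enol ether of 29 | C=C1/C=C\[C@H](O[Si](C)(C)C(C)(C)C)[C@]2(C)[C@H]([C@@H](C)[C@H](Oc3ccc(OC)cc3)C=C2)[C@H](OCc5ccc(OC)cc5)/C(O[Si](C)(C)C)=C/C1
F3 | step 12 | 2β-hydroxy decalin C8 ketone (desilyl 18) | C1[C@H](O)[C@]2(C)[C@H]([C@@H](C)[C@H](Oc3ccc(OC)cc3)C=C2)[C@H](OCc5ccc(OC)cc5)C1=O
F4 | step 12 | 2α-hydroxy decalin C8 ketone (C2 epimer of F3) | C1[C@@H](O)[C@]2(C)[C@H]([C@@H](C)[C@H](Oc3ccc(OC)cc3)C=C2)[C@H](OCc5ccc(OC)cc5)C1=O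
F5 | step 15 | C4 methyl carbonate of 24 | C#CC(OC(=O)OC)[C@H]1[C@H](O[Si](C)(C)C(C)(C)C)[C@]2(C)[C@H]([C@@H](C)[C@H](Oc3ccc(OC)cc3)C=C2)[C@H](OCc5ccc(OC)cc5)[C@@]1(O)C=C
F6 | step 18 | C8 allylic alcohol from 33 (C8 epimers) | C=C1/C=C\[C@H](O[Si](C)(C)C(C)(C)C)[C@]2(C)[C@H]([C@@H](C)[C@H](Oc3ccc(OC)cc3)C=C2)[C@H](OCc5ccc(OC)cc5)C(O)/C=C/1
F7 | step 18 | (6R,7R)-6,7-epoxy C8 alcohol (C8 configuration immaterial) | C=C1/C=C\[C@H](O[Si](C)(C)C(C)(C)C)[C@]2(C)[C@H]([C@@H](C)[C@H](Oc3ccc(OC)cc3)C=C2)[C@H](OCc5ccc(OC)cc5)C(O)[C@H]4O[C@@H]41
F8 | step 19 | (6S)-chloro-(7R)-hydroxy C8 ketone | C=C1/C=C\[C@H](O[Si](C)(C)C(C)(C)C)[C@]2(C)[C@H]([C@@H](C)[C@H](Oc3ccc(OC)cc3)C=C2)[C@H](OCc5ccc(OC)cc5)C(=O)[C@@H](O)[C@H]1Cl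
F9 | step 19 | C7 2-bromopropanoate of F8 (bromide epimers) | C=C1/C=C\[C@H](O[Si](C)(C)C(C)(C)C)[C@]2(C)[C@H]([C@@H](C)[C@H](Oc3ccc(OC)cc3)C=C2)[C@H](OCc5ccc(OC)cc5)C(=O)[C@@H](OC(=O)C(C)Br)[C@H]1Cl
A1 | alternative 1 | ring A cycloadduct with C2 aldehyde, C9 ethyl ester and C12/C13 silyl enol ether (identical with 4) | O=C[C@]1(C)[C@H]([C@@H](C)C(O[Si](CC)(CC)CC)=CC1)C(=O)OCC
A2 | alternative 2 | bicyclic C2 ketone with C11/C12 silyl enol ether, lactone and chloride in place | C=C1/C=C\C(=O)[C@]2(C)[C@H](C(C)=C(O[Si](C)(C)C(C)(C)C)CC2)[C@H](OC(C)=O)[C@]2(O)[C@@H](C)C(=O)O[C@H]2[C@H]1Cl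
A3 | alternative 2 | open-chain trienone: isopropenyl ketone (C14=C1–C2) and (E)-silyloxydiene (C10–C13) joined through C3–C9, lactone and chloride in place | C=C(C)C(=O)/C=C\C(=C)[C@H](Cl)[C@@H]1OC(=O)[C@H](C)[C@@]1(O)[C@@H](OC(C)=O)/C=C(\C)C(=C)O[Si](C)(C)C(C)(C)C
A4 | alternative 3 | complete skeleton with hydroxy lactone and C9 triethylsilyl ether | C=C1/C=C\[C@H](OC(=O)CCC)[C@]2(C)[C@H]([C@@H](C)[C@H](OC(=O)CCC)[C@@H]3O[C@@H]32)[C@H](O[Si](CC)(CC)CC)[C@]2(O)[C@@H](C)C(=O)O[C@H]2[C@H]1Cl
A5 | alternative 3 | C7 2-bromopropanoate of the ten-membered C8 ketone (bromide epimers) | C=C1/C=C\[C@H](OC(=O)CCC)[C@]2(C)[C@H]([C@@H](C)[C@H](OC(=O)CCC)[C@@H]3O[C@@H]32)[C@H](O[Si](CC)(CC)CC)C(=O)[C@@H](OC(=O)C(C)Br)[C@H]1Cl
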